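**Strategy.** The target is a twofold-symmetric bibenzyl whose two identical cyclopentane rings each carry a benzylic quaternary stereocentre (C1, S) next to the gem-dimethyl carbon (C2). The route rests on disconnecting the C1–C2 bond of both rings at once. In the forward direction a double rhodium-carbenoid 1,5 C–H insertion of an acyclic bis(α-diazo ester) closes both cyclopentanes in one operation. It turns each tertiary benzylic C1–H stereocentre, set earlier by one asymmetric hydrogenation, into the quaternary centre with retention. The precursor is a bibenzyl bearing two (S)-6-arylheptanoate chains with a diazo group α to each ester; each ester carbon later becomes one methyl of a gem-dimethyl group.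

Key step: step 6

Assumption: the enantiomer of the iridium catalyst that delivers the S centres in step 4 is identified in a small-scale trial; both antipodes of the ligand are available.

**Step 1**
Reactants: 1 3-bromo-4,5-dimethoxybenzaldehyde (2 equiv)
Product: 2 (E)-1,2-bis(3-bromo-4,5-dimethoxyphenyl)ethene
Conditions: TiCl4, Zn, pyridine, THF, reflux
Reagents that add atoms: none
Why: McMurry reductive coupling by low-valent titanium joins the two aryl halves through their future benzylic carbons; aryl bromides survive, and the alkene geometry is immaterial because the double bond is saturated in step 4.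

**Step 2**
Reactants: 2 (E)-1,2-bis(3-bromo-4,5-dimethoxyphenyl)ethene; 3 methyl 6-chloro-6-oxohexanoate (2 equiv)
Product: 6 (E)-1,2-bis[3-(6-methoxy-6-oxohexanoyl)-4,5-dimethoxyphenyl]ethene, via dilithiostilbene 4 (not isolated), via bis(arylzinc chloride) 5 (not isolated)
Conditions: n-BuLi, THF, −78 °C; ZnCl2, −78 → 0 °C; then 3, Pd(PPh3)4 (cat.), 0 °C → rt
Reagents that add atoms: n-butyllithium, [Li]CCCC (lithium only in intermediate 4); zinc chloride, Cl[Zn]Cl (zinc and chlorine only in intermediate 5); all atoms of 6 come from 2 and 3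
Why: Bromine–lithium exchange, transmetalation to zinc and Negishi acylation under zerovalent palladium catalysis install both six-carbon chains at the carbons that become the benzylic stereocentres; the arylzinc stops at the ketone and leaves the methyl esters untouched.

**Step 3**
Reactants: 6 (E)-1,2-bis[3-(6-methoxy-6-oxohexanoyl)-4,5-dimethoxyphenyl]ethene
Product: 7 (E)-1,2-bis[3-(7-methoxy-7-oxohept-1-en-2-yl)-4,5-dimethoxyphenyl]ethene
Conditions: Ph3PCH3Br, NaHMDS, THF, 0 °C → rt
Reagents that add atoms: methyltriphenylphosphonium bromide, C[P+](c1ccccc1)(c1ccccc1)c1ccccc1.[Br-]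
Why: Wittig methylenation converts both aryl ketones into 1,1-disubstituted alkenes, the ylide reacting far faster with ketones than with the remote methyl esters.

**Step 4**
Reactants: 7 (E)-1,2-bis[3-(7-methoxy-7-oxohept-1-en-2-yl)-4,5-dimethoxyphenyl]ethene
Product: 8 dimethyl (6S,6'S)-6,6'-[ethane-1,2-diylbis(2,3-dimethoxy-5,1-phenylene)]diheptanoate
Conditions: H2 (1–5 bar), [Ir(cod)(ThrePHOX)]BArF (1–2 mol%), CH2Cl2, rt
Reagents that add atoms: none
Why: Iridium N,P-catalysed asymmetric hydrogenation of unfunctionalised 1,1-disubstituted aryl alkenes sets both CH(CH3) centres as S by catalyst-controlled face selection and saturates the stilbene bond in the same operation; because the two centres are set independently, a mis-set centre should appear mainly as the meso diastereomer, so the S,S isomer should be of higher enantiomeric purity than either single event.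

**Step 5**
Reactants: 8 dimethyl (6S,6'S)-6,6'-[ethane-1,2-diylbis(2,3-dimethoxy-5,1-phenylene)]diheptanoate
Product: 11 dimethyl (6S,6'S)-2,2'-bis(diazo)-6,6'-[ethane-1,2-diylbis(2,3-dimethoxy-5,1-phenylene)]diheptanoate, via bis(lithium enolate) 9 (not isolated), via bis(trifluoroacetyl) diester 10 (not isolated)
Conditions: LDA, THF, −78 °C; CF3CO2CH2CF3, −78 °C; then MsN3, Et3N, H2O, MeCN, rt
Reagents that add atoms: methanesulfonyl azide, CS(=O)(=O)N=[N+]=[N-]; lithium diisopropylamide, CC(C)N([Li])C(C)C (lithium only in intermediate 9); 2,2,2-trifluoroethyl trifluoroacetate, O=C(OCC(F)(F)F)C(F)(F)F (trifluoroacetyl group only in intermediate 10)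
Why: Deacylative (Regitz-type, detrifluoroacetylative) diazo transfer: Claisen C-trifluoroacetylation of each ester enolate activates the α-carbon, the sulfonyl azide delivers N2 and the trifluoroacetyl group leaves as the N-acylsulfonamide, while the remote benzylic stereocentres are not touched.

**Step 6**
Reactants: 11 dimethyl (6S,6'S)-2,2'-bis(diazo)-6,6'-[ethane-1,2-diylbis(2,3-dimethoxy-5,1-phenylene)]diheptanoate
Product: 12 dimethyl (2S,2'S)-2,2'-[ethane-1,2-diylbis(2,3-dimethoxy-5,1-phenylene)]bis(2-methylcyclopentane-1-carboxylate), mixture of epimers at the ester-bearing carbons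
Conditions: Rh2(O2CCPh3)4 (2 mol%), CH2Cl2, −78 → 0 °C, slow addition of 11, high dilution
Reagents that add atoms: none
Why: Each diazo ester loses N2 at the dirhodium tetracarboxylate to give an electrophilic rhodium carbenoid, which inserts in a concerted three-centre fashion into the tertiary benzylic C–H bond lying 1,5 to the carbenoid carbon, so that the C1–C2 bond of each cyclopentane forms. The closest known reaction type is the rhodium-mediated intramolecular 1,5 C–H insertion of α-alkyl-α-diazo esters into benzylic C–H bonds to give 2-arylcyclopentanecarboxylates, a process known to proceed with retention at a stereogenic C–H carbon. Each ring closes through a six-membered chair-like transition state to a five-membered carbocycle, twice in the same molecule. The new quaternary benzylic stereocentre is controlled by the substrate alone: the S C–H centre from step 4 is converted with retention, whereas the configuration at the ester-bearing carbon is uncontrolled and irrelevant because that carbon becomes the gem-dimethyl carbon. The step needs insertion to win over 1,2-hydride shift of the α-alkyl carbenoid (which would give the Z-enoate) and over attack on the arene; the bulky triphenylacetate ligands, the low temperature and the fact that the only 1,5 C–H bond is the electron-rich tertiary benzylic one should secure this, and slow addition at high dilution suppresses carbene dimerisation.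

**Step 7**
Reactants: 12 dimethyl (2S,2'S)-2,2'-[ethane-1,2-diylbis(2,3-dimethoxy-5,1-phenylene)]bis(2-methylcyclopentane-1-carboxylate)
Product: 14 dimethyl (2R,2'R)-2,2'-[ethane-1,2-diylbis(2,3-dimethoxy-5,1-phenylene)]bis(1,2-dimethylcyclopentane-1-carboxylate), epimers at C1 and C1' (same spatial arrangement at the aryl-bearing carbons as in 12; the descriptor changes only through CIP priority), via bis(lithium enolate) 13 (not isolated)
Conditions: LDA, THF, −78 → 0 °C; MeI, DMPU, −78 °C → rt
Reagents that add atoms: iodomethane, CI; lithium diisopropylamide, CC(C)N([Li])C(C)C (lithium only in intermediate 13)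
Why: Alkylation of the ester enolate with iodomethane places the first methyl group on the future gem-dimethyl carbon; the enolate erases the uncontrolled configuration there, the new one is irrelevant, and the quaternary benzylic centre has no acidic hydrogen.

**Step 8**
Reactants: 14 dimethyl (2R,2'R)-2,2'-[ethane-1,2-diylbis(2,3-dimethoxy-5,1-phenylene)]bis(1,2-dimethylcyclopentane-1-carboxylate)
Product: 15 {ethane-1,2-diylbis[(2,3-dimethoxy-5,1-phenylene)(1,2-dimethylcyclopentane-2,1-diyl)]}dimethanol, i.e. each ester reduced to CH2OH, aryl-bearing carbons S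
Conditions: LiAlH4, THF, 0 °C → reflux
Reagents that add atoms: none
Why: Hydride reduction of the hindered neopentyl-type esters with LiAlH4 gives the primary alcohols without touching any stereocentre.

**Step 9**
Reactants: 15 the bis(hydroxymethyl) compound
Product: 16 2,2'-[ethane-1,2-diylbis(2,3-dimethoxy-5,1-phenylene)]bis(1,2-dimethylcyclopentane-1-carbaldehyde), aryl-bearing carbons R by CIP (unchanged arrangement)
Conditions: Dess–Martin periodinane, CH2Cl2, rt
Reagents that add atoms: none
Why: Dess–Martin oxidation stops at the aldehyde, which cannot enolise because its α-carbon is quaternary.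

**Step 10**
Reactants: 16 the dialdehyde
Product: 18 1,2-bis{3,4-dimethoxy-5-[(1S)-1,2,2-trimethylcyclopentyl]phenyl}ethane, via bis(hydrazone) 17 (not isolated)
Conditions: N2H4·H2O, KOH, diethylene glycol, 130 °C then 200 °C
Reagents that add atoms: hydrazine hydrate, NN.O (nitrogen only in intermediate 17)
Why: Wolff–Kishner reduction (Huang-Minlon modification) turns each formyl group into the second methyl of the gem-dimethyl unit via the hydrazone; premature loss of a methyl ether under the hot base would be inconsequential given step 11.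

**Step 11**
Reactants: 18 1,2-bis{3,4-dimethoxy-5-[(1S)-1,2,2-trimethylcyclopentyl]phenyl}ethane
Product: 19 5,5'-(ethane-1,2-diyl)bis{3-[(1S)-1,2,2-trimethylcyclopentyl]benzene-1,2-diol} (CNP0144189.1)
Conditions: BBr3, CH2Cl2, −78 °C → rt; then H2O
Reagents that add atoms: none
Why: Lewis-acid cleavage of the four aryl methyl ethers with BBr3 liberates both catechols; the all-carbon quaternary centres are inert to these conditions.

**Compound list**

1 | 3-bromo-4,5-dimethoxybenzaldehyde | COc1cc(C=O)cc(Br)c1OC | starting material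
2 | (E)-1,2-bis(3-bromo-4,5-dimethoxyphenyl)ethene | COc1cc(/C=C/c2cc(Br)c(OC)c(OC)c2)cc(Br)c1OC | intermediate
3 | methyl 6-chloro-6-oxohexanoate | COC(=O)CCCCC(Cl)=O | starting material
4 | (E)-1,2-bis(3-lithio-4,5-dimethoxyphenyl)ethene | COc1cc(/C=C/c2cc([Li])c(OC)c(OC)c2)cc([Li])c1OC | intermediate (not isolated)
5 | (E)-1,2-bis[3-(chlorozincio)-4,5-dimethoxyphenyl]ethene | COc1cc(/C=C/c2cc([Zn]Cl)c(OC)c(OC)c2)cc([Zn]Cl)c1OC | intermediate (not isolated)
6 | (E)-1,2-bis[3-(6-methoxy-6-oxohexanoyl)-4,5-dimethoxyphenyl]ethene | COC(=O)CCCCC(=O)c1cc(/C=C/c2cc(C(=O)CCCCC(=O)OC)c(OC)c(OC)c2)cc(OC)c1OC | intermediate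
7 | (E)-1,2-bis[3-(7-methoxy-7-oxohept-1-en-2-yl)-4,5-dimethoxyphenyl]ethene | COC(=O)CCCCC(=C)c1cc(/C=C/c2cc(C(=C)CCCCC(=O)OC)c(OC)c(OC)c2)cc(OC)c1OC | intermediate
8 | dimethyl (6S,6'S)-6,6'-[ethane-1,2-diylbis(2,3-dimethoxy-5,1-phenylene)]diheptanoate | COC(=O)CCCC[C@H](C)c1cc(CCc2cc([C@@H](C)CCCCC(=O)OC)c(OC)c(OC)c2)cc(OC)c1OC | intermediate
9 | bis(lithium ester enolate) of 8 | COC(O[Li])=CCCC[C@H](C)c1cc(CCc2cc([C@@H](C)CCCC=C(O[Li])OC)c(OC)c(OC)c2)cc(OC)c1OC | intermediate (not isolated)
10 | dimethyl (6S,6'S)-2,2'-bis(trifluoroacetyl)-6,6'-[ethane-1,2-diylbis(2,3-dimethoxy-5,1-phenylene)]diheptanoate, C2 epimers | COC(=O)C(C(=O)C(F)(F)F)CCC[C@H](C)c1cc(CCc2cc([C@@H](C)CCCC(C(=O)C(F)(F)F)C(=O)OC)c(OC)c(OC)c2)cc(OC)c1OC | intermediate (not isolated)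
11 | dimethyl (6S,6'S)-2,2'-bis(diazo)-6,6'-[ethane-1,2-diylbis(2,3-dimethoxy-5,1-phenylene)]diheptanoate | COC(=O)C(=[N+]=[N-])CCC[C@H](C)c1cc(CCc2cc([C@@H](C)CCCC(=[N+]=[N-])C(=O)OC)c(OC)c(OC)c2)cc(OC)c1OC | intermediate
12 | dimethyl (2S,2'S)-2,2'-[ethane-1,2-diylbis(2,3-dimethoxy-5,1-phenylene)]bis(2-methylcyclopentane-1-carboxylate), C1 epimers | COC(=O)C1CCC[C@]1(C)c1cc(CCc2cc([C@@]3(C)CCCC3C(=O)OC)c(OC)c(OC)c2)cc(OC)c1OC | intermediate
13 | bis(lithium ester enolate) of 12 | COC(O[Li])=C1CCC[C@]1(C)c1cc(CCc2cc([C@@]3(C)CCCC3=C(O[Li])OC)c(OC)c(OC)c2)cc(OC)c1OC | intermediate (not isolated)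
14 | dimethyl (2R,2'R)-2,2'-[ethane-1,2-diylbis(2,3-dimethoxy-5,1-phenylene)]bis(1,2-dimethylcyclopentane-1-carboxylate), C1 epimers | COC(=O)C1(C)CCC[C@]1(C)c1cc(CCc2cc([C@@]3(C)CCCC3(C)C(=O)OC)c(OC)c(OC)c2)cc(OC)c1OC | intermediate
15 | bis(hydroxymethyl) compound from 14 (each CO2Me reduced to CH2OH; aryl-bearing carbons S), C1 epimers | OCC1(C)CCC[C@]1(C)c1cc(CCc2cc([C@@]3(C)CCCC3(C)CO)c(OC)c(OC)c2)cc(OC)c1OC | intermediate
16 | 2,2'-[ethane-1,2-diylbis(2,3-dimethoxy-5,1-phenylene)]bis(1,2-dimethylcyclopentane-1-carbaldehyde), aryl-bearing carbons R by CIP, C1 epimers | O=CC1(C)CCC[C@]1(C)c1cc(CCc2cc([C@@]3(C)CCCC3(C)C=O)c(OC)c(OC)c2)cc(OC)c1OC | intermediate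
17 | bis(hydrazone) of 16 | NN=CC1(C)CCC[C@]1(C)c1cc(CCc2cc([C@@]3(C)CCCC3(C)C=NN)c(OC)c(OC)c2)cc(OC)c1OC | intermediate (not isolated)
18 | 1,2-bis{3,4-dimethoxy-5-[(1S)-1,2,2-trimethylcyclopentyl]phenyl}ethane | CC1(C)CCC[C@]1(C)c1cc(CCc2cc([C@@]3(C)CCCC3(C)C)c(OC)c(OC)c2)cc(OC)c1OC | intermediate
19 | 5,5'-(ethane-1,2-diyl)bis{3-[(1S)-1,2,2-trimethylcyclopentyl]benzene-1,2-diol} | CC1(C)CCC[C@]1(C)c1cc(CCc2cc(O)c(O)c([C@@]3(C)CCCC3(C)C)c2)cc(O)c1O | target

**Step count.** Total: 11 steps. Longest linear sequence: 11 steps (1 → 19); 3 is a purchased reagent that enters at step 2.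

**Steps most likely to fail**

1. Step 6 (double C–H insertion). A 1,2-hydride shift in the α-alkyl carbenoid may outrun insertion, or only one of the two carbenoids may cyclise; partial loss of configuration through a stepwise hydride-abstraction pathway is also conceivable at the electron-rich benzylic position. The fallback sets out from 2 and returns at 12, and replaces the acceptor-only carbenoid by an acceptor/acceptor one whose tether carbonyl carries no β-hydrogen; the same ring bond is formed. Dibromide 2 is acylated as in step 2 but with methyl 4-chloro-4-oxobutanoate to give (E)-1,2-bis[3-(4-methoxy-4-oxobutanoyl)-4,5-dimethoxyphenyl]ethene F1. Wittig methylenation gives (E)-1,2-bis[3-(5-methoxy-5-oxopent-1-en-2-yl)-4,5-dimethoxyphenyl]ethene F2, and the hydrogenation of step 4 gives dimethyl (4S,4'S)-4,4'-[ethane-1,2-diylbis(2,3-dimethoxy-5,1-phenylene)]dipentanoate F3. Crossed Claisen condensation with the lithium enolate of methyl acetate (LDA, MeOAc, THF, −78 °C) gives the bis(3-oxoheptanoate) F4, and diazo transfer (MsN3, Et3N, MeCN) gives the bis(2-diazo-3-oxoheptanoate) F5. Rh2(OAc)4 in CH2Cl2 then closes both rings by 1,5-insertion into the same benzylic C–H bonds with retention to give the bis(2-methyl-5-oxocyclopentane-1-carboxylate) F6. The ketone is removed by way of the bis(enol triflate) F7 (NaH, PhNTf2, THF) and hydrogenolysis with hydrogenation over PtO2 under H2, which returns to 12.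

2. Step 4 (asymmetric hydrogenation). Face discrimination at the ortho-methoxy-substituted 1,1-disubstituted alkene may be insufficient, or the alkene may isomerise to the trisubstituted isomer before reduction, either of which would erode the configuration of one or both centres. The fallback sets out from 2 and returns at 8, and sets the centres by an enantioconvergent cross-coupling instead. Bromine–lithium exchange of 2 and addition to acetaldehyde give (E)-1,2-bis[3-(1-hydroxyethyl)-4,5-dimethoxyphenyl]ethene F8 as a stereoisomer mixture, and PBr3 gives (E)-1,2-bis[3-(1-bromoethyl)-4,5-dimethoxyphenyl]ethene F9. Nickel-catalysed Negishi coupling of the racemic secondary benzylic bromides with (5-methoxy-5-oxopentyl)zinc bromide (NiBr2·diglyme, (i-Pr)-pybox of the appropriate handedness, DMA, 0 °C) gives dimethyl (6S,6'S)-6,6'-[(E)-ethene-1,2-diylbis(2,3-dimethoxy-5,1-phenylene)]diheptanoate F10. Hydrogenation of the stilbene bond (H2, Pd/C, EtOAc) returns to 8.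

3. Step 5 (double diazo transfer). C-Trifluoroacetylation of the two simple ester enolates may be incomplete (proton return, self-condensation), leaving material with only one diazo group. The fallback sets out from 8 and returns at 11, and reaches the diazo ester by sulfinate elimination from a hydrazone instead of acyl activation. Hydroxylation of the bis-enolate of 8 with 2-(phenylsulfonyl)-3-phenyloxaziridine gives the bis(2-hydroxyheptanoate) F11, and Dess–Martin oxidation gives the bis(2-oxoheptanoate) F12. Condensation with TsNHNH2 gives the bis(tosylhydrazone) F13, and Et3N in CH2Cl2 (Bamford–Stevens elimination) returns to 11.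

**Further compounds**

F1 | step 6 | (E)-1,2-bis[3-(4-methoxy-4-oxobutanoyl)-4,5-dimethoxyphenyl]ethene | COC(=O)CCC(=O)c1cc(/C=C/c2cc(C(=O)CCC(=O)OC)c(OC)c(OC)c2)cc(OC)c1OC
F2 | step 6 | (E)-1,2-bis[3-(5-methoxy-5-oxopent-1-en-2-yl)-4,5-dimethoxyphenyl]ethene | COC(=O)CCC(=C)c1cc(/C=C/c2cc(C(=C)CCC(=O)OC)c(OC)c(OC)c2)cc(OC)c1OC
F3 | step 6 | dimethyl (4S,4'S)-4,4'-[ethane-1,2-diylbis(2,3-dimethoxy-5,1-phenylene)]dipentanoate | COC(=O)CC[C@H](C)c1cc(CCc2cc([C@@H](C)CCC(=O)OC)c(OC)c(OC)c2)cc(OC)c1OC
F4 | step 6 | dimethyl (6S,6'S)-6,6'-[ethane-1,2-diylbis(2,3-dimethoxy-5,1-phenylene)]bis(3-oxoheptanoate) | COC(=O)CC(=O)CC[C@H](C)c1cc(CCc2cc([C@@H](C)CCC(=O)CC(=O)OC)c(OC)c(OC)c2)cc(OC)c1OC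
F5 | step 6 | dimethyl (6S,6'S)-2,2'-bis(diazo)-6,6'-[ethane-1,2-diylbis(2,3-dimethoxy-5,1-phenylene)]bis(3-oxoheptanoate) | COC(=O)C(=[N+]=[N-])C(=O)CC[C@H](C)c1cc(CCc2cc([C@@H](C)CCC(=O)C(=[N+]=[N-])C(=O)OC)c(OC)c(OC)c2)cc(OC)c1OC
F6 | step 6 | dimethyl 2,2'-[ethane-1,2-diylbis(2,3-dimethoxy-5,1-phenylene)]bis(2-methyl-5-oxocyclopentane-1-carboxylate), aryl-bearing carbons as in 12 | COC(=O)C1C(=O)CC[C@]1(C)c1cc(CCc2cc([C@@]3(C)CCC(=O)C3C(=O)OC)c(OC)c(OC)c2)cc(OC)c1OC
F7 | step 6 | dimethyl 5,5'-[ethane-1,2-diylbis(2,3-dimethoxy-5,1-phenylene)]bis(5-methyl-2-{[(trifluoromethyl)sulfonyl]oxy}cyclopent-1-ene-1-carboxylate) | COC(=O)C1=C(OS(=O)(=O)C(F)(F)F)CC[C@]1(C)c1cc(CCc2cc([C@@]3(C)CCC(OS(=O)(=O)C(F)(F)F)=C3C(=O)OC)c(OC)c(OC)c2)cc(OC)c1OC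
F8 | step 4 | (E)-1,2-bis[3-(1-hydroxyethyl)-4,5-dimethoxyphenyl]ethene, stereoisomer mixture | CC(O)c1cc(/C=C/c2cc(C(C)O)c(OC)c(OC)c2)cc(OC)c1OC
F9 | step 4 | (E)-1,2-bis[3-(1-bromoethyl)-4,5-dimethoxyphenyl]ethene, stereoisomer mixture | CC(Br)c1cc(/C=C/c2cc(C(C)Br)c(OC)c(OC)c2)cc(OC)c1OC
F10 | step 4 | dimethyl (6S,6'S)-6,6'-[(E)-ethene-1,2-diylbis(2,3-dimethoxy-5,1-phenylene)]diheptanoate | COC(=O)CCCC[C@H](C)c1cc(/C=C/c2cc([C@@H](C)CCCCC(=O)OC)c(OC)c(OC)c2)cc(OC)c1OC
F11 | step 5 | dimethyl (6S,6'S)-2,2'-dihydroxy-6,6'-[ethane-1,2-diylbis(2,3-dimethoxy-5,1-phenylene)]diheptanoate, C2 epimers | COC(=O)C(O)CCC[C@H](C)c1cc(CCc2cc([C@@H](C)CCCC(O)C(=O)OC)c(OC)c(OC)c2)cc(OC)c1OC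
F12 | step 5 | dimethyl (6S,6'S)-2,2'-dioxo-6,6'-[ethane-1,2-diylbis(2,3-dimethoxy-5,1-phenylene)]diheptanoate | COC(=O)C(=O)CCC[C@H](C)c1cc(CCc2cc([C@@H](C)CCCC(=O)C(=O)OC)c(OC)c(OC)c2)cc(OC)c1OC
F13 | step 5 | bis(4-methylbenzenesulfonylhydrazone) of F12 | COC(=O)C(=NNS(=O)(=O)c1ccc(C)cc1)CCC[C@H](C)c1cc(CCc2cc([C@@H](C)CCCC(=NNS(=O)(=O)c3ccc(C)cc3)C(=O)OC)c(OC)c(OC)c2)cc(OC)c1OC
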